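At late times this closed flask holds what two rival routes have made of its substrate, so the split between them is what has to be reckoned.

    substrate + enzyme → target + enzyme, rate k1*[substrate]*[enzyme]/(1 + ([substrate]/Km1) + ([substrate]/Ksi1)^2) (Km1 = 0.88 mM, Ksi1 = 0.17 mM, k1 = 1.3 × 10⁷ M⁻¹ s⁻¹)
    enzyme + added ligand ⇌ idle complex, settled at all times (K2 = 1.2 × 10⁶ M⁻¹)
    2 substrate → self-condensation product (k3 = 74 M⁻¹ s⁻¹)
    enzyme → spent catalyst (k4 = 0.0055 s⁻¹)

substrate 2.0 mM; enzyme 0.01 mol%; added ligand 0.73 µM; time 1.5 h

- a species is counted by the substrate in it: one self-condensation product counts as two
- where a step has two of a species, its rate is k times that concentration squared, and two are used at each turn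
- the reaction counts as stopped when no species that holds the substrate changes by six tenths of a point or more over the second half of the time
- run time (flask): 1.5 h

1. which holds at 1.5 h: what has brought the reaction to rest, or that it has not come to rest (all of the substrate has reacted / it is still moving)
2. part of the substrate gone at 1.5 h
3. the target standing at 1.5 h, as a percentage of the substrate charged

With the main step alone, the substrate ends as target, a yield of 100 percent. Self-condensation is added next. At the charge the squared inhibition term stands at 138, against 3.27 for the other two terms. While that squared term leads, the ratio of substrate used by enzyme to substrate used by condensation, a selectivity factor, goes as the inverse cube of [substrate]. With all 0.200 µM of enzyme free, that ratio reaches one at 0.798 mM. As a reckoning, substrate above this level is counted as condensed and substrate below it as target. The yield is then this level over the charge, 39.9%.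

The added ligand comes next. Against its full charge, 53.3% of the enzyme stays free. The bound part holds 0.0934 µM of ligand, and with that correction, leaving 0.637 µM, the free share is 56.7%. The crossover level, the [substrate] at which free enzyme and condensation use substrate equally, falls to 0.660 mM, and the yield to 33.0%.

Spent catalyst comes last. Near the crossover, the first half-life of [substrate] by condensation alone is about 10.2 s, while the mean life of enzyme is 182 s. About 5.63% of the enzyme goes in that time. The run is much longer, so this reckoning commits to complete conversion and 33.0% target.

The forecast states that all of the substrate has reacted, with conversion 100% and target 36%, above this reckoning, holding that “the target forms mainly once the substrate has fallen below about 0.6 mM”.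

In the simulated flask all of the substrate has reacted, with conversion 100% and target 36.6%, which is 3.6 percentage points above the crossover rule. In this flask half of the condensation turnover is done by 0.0268 min, earlier than half of the turnover to target at 0.129 min, and at 7.7 s the step to target uses substrate 3.6 times as fast as condensation. The neighbour flask with 0.004 mol% of enzyme has a reckoned free share of 54.6% and a crossover level of 0.480 mM, so the rule gives 24.0%, and that flask holds 26.5% target.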